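**Plan**
1. Numbering used (kaurane-type): ring A = C1–C5/C10 (C4 carries CH3 and the lactone carbonyl C19; C10 carries CH3 and OH); lactone O–C6H; link C7H2; bicyclo[3.2.1]octenone (rings C/D) = C8 (quaternary bridgehead), C9=O, C11=C12, C13, C14, C15 (OAc), C16=C17H2.
2. Retrosynthesis: the acetate and C16=C17 are late adjustments of a C15 ketone; ring C is opened at C11=C12 (retro-aldol condensation), which turns bridgehead C8 into the central carbon of a cyclopentane 1,3-diketone; then C7–C8 and O–C6 are cut together (oxidative radical carbolactonisation) to give vinyl hydroxy acid 9 (ring A) and diketone 16 (ring D).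
3. Enabling feature: C8 lies between two oxygenated carbons (C9 and C15), so with ring C open it is an oxidisable 1,3-dicarbonyl C–H; C19(=O)–C4–C5–C6–C7 is a pent-4-enoic acid array, so a C8 radical can add to C7 and the C19 carboxylate can close the γ-lactone at C6.
4. Forward: ring A by Diels–Alder reaction, C10–OH by epoxidation and hydride opening; ring D by Diels–Alder reaction, ozonolytic C=C cleavage and Claisen re-closure (six- to five-membered ring, C13 kept); the coupling forms the lactone; ring C by aldol condensation; then C17, C15–OH and the acetate.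
5. Stereochemistry: C4/C5 and C13 from two catalytic asymmetric Diels–Alder reactions; C10 from face-selective epoxidation; C8 (1,3-induction from C13) and C6 (lactone closure) in the key step, both through planar radicals; C15 from exo-face hydride delivery on the bicycle.

Key step: step 10

Remarks: "L–CH2" stands for [(3R,3aS,4R,7aR)-4-hydroxy-4,7a-dimethyl-1-oxo-octahydro-2-benzofuran-3-yl]methyl, the ring A/lactone unit of the target. The two Diels–Alder catalysts (steps 2 and 6) are taken in the enantiomeric form that delivers the configurations drawn; which antipode that is has to be confirmed on the first adduct.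

**Step 1**
Reactants: 1 but-3-en-2-one (methyl vinyl ketone); 2 allylmagnesium bromide
Product: 4 (3E)-3-methylhexa-1,3,5-triene, via 3-methylhexa-1,5-dien-3-ol 3 (not isolated)
Conditions: Et2O, −78 to 0 °C; H2O quench; then KHSO4 (cat.), hydroquinone, 110 °C, triene distilled out as formed
Reagents that add atoms: none
Why: 1,2-Grignard addition to the enone carbonyl gives tertiary alcohol 3, whose acid-catalysed dehydration should give the conjugated triene as a 3E/3Z mixture, used as such because only the 3E isomer can reach the s-cis diene geometry needed in step 2.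

**Step 2**
Reactants: 4 (3E)-3-methylhexa-1,3,5-triene; 5 2-methylprop-2-enal (methacrolein)
Product: 6 (1R,2S)-2-ethenyl-1,3-dimethylcyclohex-3-ene-1-carbaldehyde
Conditions: chiral cationic oxazaborolidine Lewis acid (B-o-tolyl, diphenylprolinol-derived, activated with Tf2NH, 10 mol%), CH2Cl2, −78 to −40 °C
Reagents that add atoms: none
Why: Catalytic enantioselective Diels–Alder reaction in which the Lewis-acid-bound aldehyde adds to the C1–C4 diene unit of the triene (C4 carries the spectator vinyl group) with "ortho" regiochemistry and through the endo-formyl transition state, so that quaternary C4 and C5 are set with vinyl cis to CHO, the catalyst shielding one face of the dienophile.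

**Step 3**
Reactants: 6 (1R,2S)-2-ethenyl-1,3-dimethylcyclohex-3-ene-1-carbaldehyde
Product: 7 (1S,2R,3R,6R)-2-ethenyl-1,3-dimethyl-7-oxabicyclo[4.1.0]heptane-3-carbaldehyde
Conditions: dimethyldioxirane (1.05 equiv, acetone solution), CH2Cl2, −20 °C
Reagents that add atoms: dimethyldioxirane, CC1(C)OO1
Why: Epoxidation should be chemoselective for the electron-rich trisubstituted ring alkene and occur on the face anti to the adjacent vinyl (and formyl) groups, which fixes the configuration of the future carbinol carbon C10.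

**Step 4**
Reactants: 7 (1S,2R,3R,6R)-2-ethenyl-1,3-dimethyl-7-oxabicyclo[4.1.0]heptane-3-carbaldehyde
Product: 8 (1R,2R,3R)-2-ethenyl-3-(hydroxymethyl)-1,3-dimethylcyclohexan-1-ol
Conditions: LiAlH4, THF, 0 °C to reflux; H2O/aq. NaOH work-up
Reagents that add atoms: none
Why: Hydride reduction of the aldehyde and SN2 opening of the trisubstituted epoxide at its less substituted carbon (C1) leave the tertiary alcohol at C10 with retention, OH trans to the vinyl group.

**Step 5**
Reactants: 8 (1R,2R,3R)-2-ethenyl-3-(hydroxymethyl)-1,3-dimethylcyclohexan-1-ol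
Product: 9 (1R,2R,3R)-2-ethenyl-3-hydroxy-1,3-dimethylcyclohexane-1-carboxylic acid
Conditions: TEMPO (10 mol%), NaClO2, NaOCl (cat.), MeCN/phosphate buffer pH 6.7, 35 °C
Reagents that add atoms: sodium chlorite, [Na+].[O-]Cl=O
Why: Nitroxyl-catalysed oxidation (oxoammonium, then chlorite) takes the primary neopentyl alcohol to the acid, while the tertiary alcohol cannot be oxidised and the near-neutral buffer spares the vinyl group.

**Step 6**
Reactants: 10 2-methylbuta-1,3-diene (isoprene); 11 prop-2-enal (acrolein)
Product: 12 (1R)-4-methylcyclohex-3-ene-1-carbaldehyde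
Conditions: 5-benzyl-2,2,3-trimethylimidazolidin-4-one hydrochloride (10 mol%), MeNO2/H2O, rt
Reagents that add atoms: none
Why: Enantioselective organocatalytic Diels–Alder reaction in which the chiral iminium ion of acrolein reacts with isoprene with "para" regiochemistry and sets the single stereocentre, the future C13.

**Step 7**
Reactants: 12 (1R)-4-methylcyclohex-3-ene-1-carbaldehyde
Product: 13 (4R)-4-(dimethoxymethyl)-1-methylcyclohex-1-ene
Conditions: HC(OMe)3, MeOH, TsOH·H2O (cat.), rt
Reagents that add atoms: methanol, CO; trimethyl orthoformate, COC(OC)OC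
Why: Acid-catalysed acetalisation with orthoformate as water scavenger masks the aldehyde against ozone, base and the radical coupling.

**Step 8**
Reactants: 13 (4R)-4-(dimethoxymethyl)-1-methylcyclohex-1-ene
Product: 15 methyl (3R)-3-(dimethoxymethyl)-6-oxoheptanoate, via methoxy hydroperoxide 14 (not isolated)
Conditions: O3, CH2Cl2/MeOH, NaHCO3, −78 °C; then Ac2O, Et3N, 0 °C to rt
Reagents that add atoms: ozone, [O-][O+]=O; methanol, CO
Why: Ozonolysis in methanol cleaves the ring C=C with C13 untouched, the carbonyl oxide on the former CH carbon being trapped as methoxy hydroperoxide 14, which Ac2O/Et3N dehydrates to the methyl ester while the other terminus is the methyl ketone.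

**Step 9**
Reactants: 15 methyl (3R)-3-(dimethoxymethyl)-6-oxoheptanoate
Product: 16 (4R)-2-acetyl-4-(dimethoxymethyl)cyclopentan-1-one (C2 epimers and enol)
Conditions: KOtBu (1.1 equiv), THF, 0 °C to rt; AcOH quench
Reagents that add atoms: none
Why: Intramolecular Claisen (Dieckmann-type) condensation in which the internal ketone enolate (C8) attacks the ester to close the five-membered ring in preference to the seven-membered alternative, driven by deprotonation of the 1,3-diketone; C8 is stereochemically labile, C13 is not.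

**Step 10**
Reactants: 9 (1R,2R,3R)-2-ethenyl-3-hydroxy-1,3-dimethylcyclohexane-1-carboxylic acid; 16 (4R)-2-acetyl-4-(dimethoxymethyl)cyclopentan-1-one
Product: 17 (2S,4R)-2-acetyl-4-(dimethoxymethyl)-2-(L–CH2)cyclopentan-1-one
Conditions: Mn(OAc)3·2H2O (2.2 equiv), Cu(OAc)2·H2O (0.2 equiv), KOAc, AcOH, 25–40 °C, argon; 16 in 1.5-fold excess
Reagents that add atoms: none
Why: Proposed new method: trivalent manganese oxidises the enolised 1,3-diketone 16 (either C8 epimer or the enol) to a planar, electrophilic C8 radical that adds to the terminal carbon C7 of the vinyl group of 9, and the resulting C6 radical, which sits γ to the C19 carboxyl, is oxidised (Mn(OAc)3, relayed by Cu(OAc)2) with transfer of the carboxylate oxygen to C6; the closest known reaction types are the Mn(OAc)3-mediated oxidative addition of 1,3-dicarbonyl compounds to terminal alkenes and the Mn(OAc)3 γ-lactone synthesis from alkenes and acetic acid, in which the same kind of γ-carboxyalkyl radical is oxidised to a lactone. The only ring closed is the γ-lactone, by 5-exo attack of the carboxylate oxygen on C6, which can only give the cis-fused ring because C19 and C6 are cis on ring A. C8 is set by approach of the alkene to the face of the cyclopentanone radical anti to the C13 dimethoxymethyl group (1,3-induction), which places the acetyl group cis to C13 as ring C will need; C6 is set in the ring closure, where the new C7 chain should take the convex face of the bicyclic lactone, anti to quaternary C10. Chemoselectivity rests on 16 being the only readily enolised, oxidisable C–H acid (9 has a quaternary α-carbon and a single alkene, 16 has no alkene), and regioselectivity on attack at the unhindered CH2 terminus.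

**Step 11**
Reactants: 17 (2S,4R)-2-acetyl-4-(dimethoxymethyl)-2-(L–CH2)cyclopentan-1-one
Product: 19 (1R,5R)-1-(L–CH2)bicyclo[3.2.1]oct-3-ene-2,7-dione, via keto aldehyde 18 (not isolated)
Conditions: PPTS, acetone/H2O, 45 °C; solvent change; then Bn2NH·CF3CO2H, toluene, 60 °C
Reagents that add atoms: none
Why: Acetal hydrolysis followed by amine-salt-catalysed intramolecular aldol condensation of the methyl ketone (C11) onto the aldehyde (C12), the only geometrically possible aldol mode, closes the six-membered ring C as the bridged enone; C13 may epimerise in 18 but only the cis isomer can cyclise.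

**Step 12**
Reactants: 19 (1R,5R)-1-(L–CH2)bicyclo[3.2.1]oct-3-ene-2,7-dione
Product: 20 (1S,5S)-6-methylidene-1-(L–CH2)bicyclo[3.2.1]oct-3-ene-2,7-dione
Conditions: paraformaldehyde, N-methylanilinium trifluoroacetate, THF, 65 °C
Reagents that add atoms: formaldehyde (from paraformaldehyde), C=O
Why: Mannich-type α-methylenation (iminium addition to the enol, then β-elimination of N-methylaniline) at C16, the only enolisable position, since C8 and C13 are bridgeheads and the lactone has no α-hydrogen.

**Step 13**
Reactants: 20 (1S,5S)-6-methylidene-1-(L–CH2)bicyclo[3.2.1]oct-3-ene-2,7-dione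
Product: 21 (1R,5S,7R)-7-hydroxy-6-methylidene-1-(L–CH2)bicyclo[3.2.1]oct-3-en-2-one
Conditions: NaBH4 (1.0 equiv), CeCl3·7H2O, MeOH, −78 °C
Reagents that add atoms: none
Why: Luche reduction, in which 1,2-hydride addition to the C15 carbonyl from the exo face (the side of the one-carbon bridge C14), as is usual for bicyclo[3.2.1]octan-6-ones, should give the endo alcohol with the required C15 configuration; preference for the strained five-membered-ring C15 ketone over the C9 enone carbonyl is expected but is the weak point (see below).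

**Step 14**
Reactants: 21 (1R,5S,7R)-7-hydroxy-6-methylidene-1-(L–CH2)bicyclo[3.2.1]oct-3-en-2-one
Product: 22 (1R,5S,7R)-6-methylidene-2-oxo-1-(L–CH2)bicyclo[3.2.1]oct-3-en-7-yl acetate (target, CNP0172716.1)
Conditions: Ac2O (1.2 equiv), DMAP (cat.), pyridine, CH2Cl2, 0 °C to rt
Reagents that add atoms: acetic anhydride, CC(=O)OC(C)=O
Why: DMAP-catalysed acylation of the secondary allylic alcohol, under which the hindered tertiary C10–OH should not react, gives the target.

**Compound list**
1 | but-3-en-2-one (methyl vinyl ketone) | CC(=O)C=C | starting material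
2 | allylmagnesium bromide | C=CC[Mg]Br | starting material
3 | 3-methylhexa-1,5-dien-3-ol (racemic) | C=CCC(C)(O)C=C | intermediate
4 | (3E)-3-methylhexa-1,3,5-triene (formed together with the unreactive 3Z isomer) | C=C/C=C(C)/C=C | intermediate
5 | 2-methylprop-2-enal (methacrolein) | CC(=C)C=O | starting material
6 | (1R,2S)-2-ethenyl-1,3-dimethylcyclohex-3-ene-1-carbaldehyde | O=C[C@]1(C)CCC=C(C)[C@@H]1C=C | intermediate
7 | (1S,2R,3R,6R)-2-ethenyl-1,3-dimethyl-7-oxabicyclo[4.1.0]heptane-3-carbaldehyde | O=C[C@]1(C)CC[C@H]2O[C@@]2(C)[C@@H]1C=C | intermediate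
8 | (1R,2R,3R)-2-ethenyl-3-(hydroxymethyl)-1,3-dimethylcyclohexan-1-ol | OC[C@]1(C)CCC[C@@](C)(O)[C@@H]1C=C | intermediate
9 | (1R,2R,3R)-2-ethenyl-3-hydroxy-1,3-dimethylcyclohexane-1-carboxylic acid | OC(=O)[C@]1(C)CCC[C@@](C)(O)[C@@H]1C=C | intermediate
10 | 2-methylbuta-1,3-diene (isoprene) | CC(=C)C=C | starting material
11 | prop-2-enal (acrolein) | C=CC=O | starting material
12 | (1R)-4-methylcyclohex-3-ene-1-carbaldehyde | O=C[C@H]1CC=C(C)CC1 | intermediate
13 | (4R)-4-(dimethoxymethyl)-1-methylcyclohex-1-ene | COC(OC)[C@H]1CC=C(C)CC1 | intermediate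
14 | (5R)-5-(dimethoxymethyl)-7-hydroperoxy-7-methoxyheptan-2-one (C7 epimers) | COC(OO)C[C@@H](CCC(C)=O)C(OC)OC | intermediate
15 | methyl (3R)-3-(dimethoxymethyl)-6-oxoheptanoate | COC(=O)C[C@@H](CCC(C)=O)C(OC)OC | intermediate
16 | (4R)-2-acetyl-4-(dimethoxymethyl)cyclopentan-1-one (C2 epimers and enol) | CC(=O)C1C[C@@H](C(OC)OC)CC1=O | intermediate
17 | (2S,4R)-2-acetyl-4-(dimethoxymethyl)-2-(L–CH2)cyclopentan-1-one | CC(=O)[C@@]1(C[C@H]2OC(=O)[C@]3(C)CCC[C@@](C)(O)[C@H]23)C[C@@H](C(OC)OC)CC1=O | intermediate
18 | (1R,3S)-3-acetyl-4-oxo-3-(L–CH2)cyclopentane-1-carbaldehyde | CC(=O)[C@@]1(C[C@H]2OC(=O)[C@]3(C)CCC[C@@](C)(O)[C@H]23)C[C@@H](C=O)CC1=O | intermediate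
19 | (1R,5R)-1-(L–CH2)bicyclo[3.2.1]oct-3-ene-2,7-dione | O=C1C[C@@H]2C=CC(=O)[C@@]1(C[C@H]3OC(=O)[C@]4(C)CCC[C@@](C)(O)[C@H]34)C2 | intermediate
20 | (1S,5S)-6-methylidene-1-(L–CH2)bicyclo[3.2.1]oct-3-ene-2,7-dione | C=C1[C@@H]2C=CC(=O)[C@@](C[C@H]3OC(=O)[C@]4(C)CCC[C@@](C)(O)[C@H]34)(C2)C1=O | intermediate
21 | (1R,5S,7R)-7-hydroxy-6-methylidene-1-(L–CH2)bicyclo[3.2.1]oct-3-en-2-one | C=C1[C@@H]2C=CC(=O)[C@@](C[C@H]3OC(=O)[C@]4(C)CCC[C@@](C)(O)[C@H]34)(C2)[C@@H]1O | intermediate
22 | (1R,5S,7R)-6-methylidene-2-oxo-1-(L–CH2)bicyclo[3.2.1]oct-3-en-7-yl acetate (CNP0172716.1) | C=C1[C@@H]2C=CC(=O)[C@@](C[C@H]3OC(=O)[C@]4(C)CCC[C@@](C)(O)[C@H]34)(C2)[C@@H]1OC(C)=O | target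

**Step count and risks**
Total steps: 14. Longest linear sequence: 10 steps (steps 1–5, then 10–14); the ring D branch is steps 6–9.

The three steps most likely to fail:

1. Step 10 (the step labelled as a proposed new method). The C6 radical may be reduced, eliminated to an alkene or captured by a ketone oxygen instead of being lactonised, and facial selectivity at C8 or C6 may be low. Fallback with known chemistry, setting out from 16 and 9 and coming back at 17: N-bromosuccinimide should convert 16 into the bromo diketone (4S)-2-acetyl-2-bromo-4-(dimethoxymethyl)cyclopentan-1-one F1. Visible-light atom-transfer radical addition (Ir(ppy)3, blue light, MeCN) of F1 across the vinyl group of 9 should give the γ-bromo acid (1R,2R,3R)-2-{2-[(1S,4R)-1-acetyl-4-(dimethoxymethyl)-2-oxocyclopentyl]-1-bromoethyl}-3-hydroxy-1,3-dimethylcyclohexane-1-carboxylic acid F2 as C–Br epimers. K2CO3 in DMF should then close the lactone by intramolecular SN2 displacement with inversion, returning 17 after separation from its C6 epimer.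

2. Step 13. Hydride may be delivered to the C9 enone carbonyl, or to the endo face of C15 (loss of chemo- or facial selectivity). Fallback, setting out from 19 and coming back at 22, which never creates the second enone before the reduction: LiN(SiMe3)2 and dimethyl(methylidene)ammonium iodide should give the Mannich base (1S,5S,6R)-6-[(dimethylamino)methyl]-1-(L–CH2)bicyclo[3.2.1]oct-3-ene-2,7-dione F3. NaBH4 in MeOH/CH2Cl2 at −78 °C should reduce the saturated C15 ketone in preference to the conjugated C9 ketone, giving the amino alcohol (1R,5S,6R,7R)-6-[(dimethylamino)methyl]-7-hydroxy-1-(L–CH2)bicyclo[3.2.1]oct-3-en-2-one F4. Ac2O/DMAP should give the acetate (1R,5S,6R,7R)-6-[(dimethylamino)methyl]-2-oxo-1-(L–CH2)bicyclo[3.2.1]oct-3-en-7-yl acetate F5. m-CPBA should give its N-oxide (1R,5S,6R,7R)-6-[(dimethyloxidoammonio)methyl]-2-oxo-1-(L–CH2)bicyclo[3.2.1]oct-3-en-7-yl acetate F6, whose Cope elimination on warming should release the exocyclic methylene and give 22.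

3. Step 2. Regio-, endo- or enantiofacial control may be insufficient in the catalysed cycloaddition, or the triene may oligomerise under the Lewis acid. Fallback by resolution, setting out from 4 and 5 and coming back at 9: an EtAlCl2-promoted cycloaddition (CH2Cl2, −78 °C) would give 6 together with its enantiomer (1S,2R)-2-ethenyl-1,3-dimethylcyclohex-3-ene-1-carbaldehyde F7. Carried through steps 3 to 5, the racemate would give 7, 8 and 9 together with their enantiomers (1R,2S,3S,6S)-2-ethenyl-1,3-dimethyl-7-oxabicyclo[4.1.0]heptane-3-carbaldehyde F8, (1S,2S,3S)-2-ethenyl-3-(hydroxymethyl)-1,3-dimethylcyclohexan-1-ol F9 and (1S,2S,3S)-2-ethenyl-3-hydroxy-1,3-dimethylcyclohexane-1-carboxylic acid F10. Crystallisation of the salt 1-phenylethylammonium (1R,2R,3R)-2-ethenyl-3-hydroxy-1,3-dimethylcyclohexane-1-carboxylate F11 (made with whichever enantiomer of the amine delivers 9 as the less soluble salt) and acidification would return enantiopure 9.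

**Further compounds**
F1 | step 10 | (4S)-2-acetyl-2-bromo-4-(dimethoxymethyl)cyclopentan-1-one (both C2 epimers) | CC(=O)C1(Br)C[C@@H](C(OC)OC)CC1=O
F2 | step 10 | (1R,2R,3R)-2-{2-[(1S,4R)-1-acetyl-4-(dimethoxymethyl)-2-oxocyclopentyl]-1-bromoethyl}-3-hydroxy-1,3-dimethylcyclohexane-1-carboxylic acid (both C–Br epimers) | CC(=O)[C@@]1(CC(Br)[C@H]2[C@](C)(O)CCC[C@@]2(C)C(=O)O)C[C@@H](C(OC)OC)CC1=O
F3 | step 13 | (1S,5S,6R)-6-[(dimethylamino)methyl]-1-(L–CH2)bicyclo[3.2.1]oct-3-ene-2,7-dione | O=C1[C@@H](CN(C)C)[C@@H]2C=CC(=O)[C@@]1(C[C@H]3OC(=O)[C@]4(C)CCC[C@@](C)(O)[C@H]34)C2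
F4 | step 13 | (1R,5S,6R,7R)-6-[(dimethylamino)methyl]-7-hydroxy-1-(L–CH2)bicyclo[3.2.1]oct-3-en-2-one | O[C@@H]1[C@@H](CN(C)C)[C@@H]2C=CC(=O)[C@@]1(C[C@H]3OC(=O)[C@]4(C)CCC[C@@](C)(O)[C@H]34)C2
F5 | step 13 | (1R,5S,6R,7R)-6-[(dimethylamino)methyl]-2-oxo-1-(L–CH2)bicyclo[3.2.1]oct-3-en-7-yl acetate | CC(=O)O[C@@H]1[C@@H](CN(C)C)[C@@H]2C=CC(=O)[C@@]1(C[C@H]3OC(=O)[C@]4(C)CCC[C@@](C)(O)[C@H]34)C2
F6 | step 13 | (1R,5S,6R,7R)-6-[(dimethyloxidoammonio)methyl]-2-oxo-1-(L–CH2)bicyclo[3.2.1]oct-3-en-7-yl acetate (N-oxide of F5) | CC(=O)O[C@@H]1[C@@H](C[N+](C)(C)[O-])[C@@H]2C=CC(=O)[C@@]1(C[C@H]3OC(=O)[C@]4(C)CCC[C@@](C)(O)[C@H]34)C2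
F7 | step 2 | (1S,2R)-2-ethenyl-1,3-dimethylcyclohex-3-ene-1-carbaldehyde (enantiomer of 6) | O=C[C@@]1(C)CCC=C(C)[C@H]1C=C
F8 | step 2 | (1R,2S,3S,6S)-2-ethenyl-1,3-dimethyl-7-oxabicyclo[4.1.0]heptane-3-carbaldehyde (enantiomer of 7) | O=C[C@@]1(C)CC[C@@H]2O[C@]2(C)[C@H]1C=C
F9 | step 2 | (1S,2S,3S)-2-ethenyl-3-(hydroxymethyl)-1,3-dimethylcyclohexan-1-ol (enantiomer of 8) | OC[C@@]1(C)CCC[C@](C)(O)[C@H]1C=C
F10 | step 2 | (1S,2S,3S)-2-ethenyl-3-hydroxy-1,3-dimethylcyclohexane-1-carboxylic acid (enantiomer of 9) | OC(=O)[C@@]1(C)CCC[C@](C)(O)[C@H]1C=C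
F11 | step 2 | 1-phenylethylammonium (1R,2R,3R)-2-ethenyl-3-hydroxy-1,3-dimethylcyclohexane-1-carboxylate (the structure does not show the hand of the amine) | [O-]C(=O)[C@]1(C)CCC[C@@](C)(O)[C@@H]1C=C.CC([NH3+])c1ccccc1
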